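Start from the easy step: first product made just before work-up has had no time to decay.

    reagent + first product → double product (k1 = 0.0062 M⁻¹ s⁻¹)
    reagent + double product → triple product (k2 = 0.20 M⁻¹ s⁻¹)
    starting material ⇌ dormant form (K3 = 1.3, k3 = 0.0033 s⁻¹)
    starting material + reagent → first product (k4 = 0.27 M⁻¹ s⁻¹)
    first product → over-reaction product (k5 = 0.0057 s⁻¹)

| flask | starting material | reagent | time | remark |
|---|---|---|---|---|
| Saturday's | 37 mM (fed, over 6.00 min) | 38.9 mM | 6.0 min | a stirred flask in which starting material is dosed at a steady rate over 6.00 min without added volume, worked up at 6.0 min |
| Tuesday's | 37 mM | 38.9 mM (fed, over 6.00 min) | 6.0 min | a stirred flask in which reagent is dosed at a steady rate over 6.00 min without added volume, worked up at 6.0 min |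
| Sunday's | 37 mM | 38.9 mM | 6.0 min | everything together in a closed stirred flask, run for 6.0 min |
| Friday's | 37 mM | 38.9 mM |  | one stirred flow tank at steady state, fed with the mixture as stated, mean residence time 6.0 min |

- the stated concentrations are those of everything mixed, before any reaction; amounts are the same in each set-up
- the feed brings no volume worth counting
- run time (Saturday's): 6.0 min

- the set-up with the highest amount of first product at the outlet or at the end, in percent of the starting material put in ("none" if the first two lie within 2 percentage points) (Saturday's / Tuesday's / Sunday's / Friday's / none)
- amount of first product at the outlet or at the end, in percent of the starting material put in, Saturday's
- amount of first product at the outlet or at the end, in percent of the starting material put in, Tuesday's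
- amount of first product at the outlet or at the end, in percent of the starting material put in, Sunday's
- amount of first product at the outlet or at the end, in percent of the starting material put in, Friday's

We order the clocks from fast to slow, each step counted by itself.

| Event | Time |
|---|---|
| half-life of starting material against reagent at charge | 1.1 min |
| half-life of first product going to over-reaction product | 2.0 min |
| half-life of starting material going to dormant form, forward step | 3.5 min |
| the run | 6.0 min |
| half-life of first product against reagent at charge | 48 min |

With reagent as charged, starting material meets reagent faster than it slips into the dormant form. First product decays well within the run, so early product is lost. Its attack by reagent is slower than the run, so we drop double product and triple product.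

The run lasts 2.05 decay lifetimes, and the oldest portion survives to 12.8%. Averaging the survival curve over the run gives 42.5%. This is the keep factor, the share of first product still standing at the end when it is made at an even pace through the run.

We try it on Saturday's, where starting material goes in at a steady rate, and take the making there as even. We guess that reagent falls to 0.5 of its charge and replace its curve by the straight-line mean. This gives a pseudo-first-order constant of 0.473 min⁻¹, or 0.671 min⁻¹ with the forward step to dormant form added. The same averaging, with the way back left out, says that 75.6% of the feed reacts, and 70.5% of that becomes first product. So 53.3% is made, which uses 50.7% of the reagent and fits the guess. Our figure for Saturday's is 22.6%.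

The forecast, holding that “the yield depends mainly on how late it is made”, names Saturday's as best, with 22.7% (20.5% to 25%), then 19.2% for Tuesday's, 16.5% for Sunday's and 17% for Friday's.

The simulation names Saturday's as best, with 23.9%, then 19.7% for Tuesday's, 16.5% for Sunday's and 17.1% for Friday's, each inside the forecast's range. At the end of Saturday's, over-reaction product stands at 28.0%, double product at 0.455% and triple product at 0.356%. First product and all that came from it therefore total 52.7%, and the keep factor 42.5% turns that into 22.4%. The same total for Tuesday's is 44.9%, which the keep factor turns into 19.1%, against 19.7% standing.

The numbers of this flask were chosen freely; the rest is arithmetic.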